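**Retrosynthetic overview**
1. Rings A and B are bought: methoxyhydroquinone 1 (ring A) and (3,4,5-trimethoxyphenyl)acetic acid 2 (ring B plus C-3 and C-4).
2. First disconnection, the C-4/C-4a aryl–acyl bond: Friedel–Crafts C-acylation of 1 with 2 gives deoxybenzoin 3.
3. Second disconnection, O-1/C-2 and C-2/C-3: one carbon from DMF goes onto the CH2 of 3 (enaminone 4, not isolated), and the ortho-OH closes onto it to give isoflavone 5, the target.
4. Ring order: ring C (the pyranone) is the only ring formed, and it is formed last.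
5. No protecting groups: the 6-OH of the target is the second OH of 1, carried through free.

Assumption: the target has no stereocentre and is achiral, so "single enantiomer" means the compound as drawn and no stereocontrol is needed.

**Route**

Step 1
Reactants: 1 methoxyhydroquinone (2-methoxybenzene-1,4-diol); 2 (3,4,5-trimethoxyphenyl)acetic acid
Product: 3 1-(2,5-dihydroxy-4-methoxyphenyl)-2-(3,4,5-trimethoxyphenyl)ethan-1-one
Conditions: BF3·OEt2 (neat, as solvent), Ar, 85 °C, 3 h; then ice/H2O; recrystallise
Reagents that add atoms: none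
Why: BF3-promoted Friedel–Crafts C-acylation (any O-acyl ester is funnelled on by Fries rearrangement) goes to C-5 of 1, the only ring position that is both ortho to a free OH and para to the OMe, and the hydrogen-bonded ortho-hydroxy ketone formed is deactivated against a second acylation; water is the only co-product and no stereocentre is formed.

Step 2
Reactants: 3 1-(2,5-dihydroxy-4-methoxyphenyl)-2-(3,4,5-trimethoxyphenyl)ethan-1-one
Product: 5 6-hydroxy-7-methoxy-3-(3,4,5-trimethoxyphenyl)-4H-chromen-4-one, via enaminone 4 (not isolated)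
Conditions: DMF, BF3·OEt2 (3 equiv, Lewis acid only), MsCl (3 equiv), 50 → 85 °C, 2 h; then H2O
Reagents that add atoms: N,N-dimethylformamide (DMF), CN(C)C=O
Why: In this Vilsmeier–Haack-type one-carbon annulation, the iminium salt made from DMF and MsCl C-formylates the BF3-activated benzylic CH2 of 3 to enaminone 4, whose ortho-OH adds to the enamine carbon and expels dimethylamine (addition–elimination) to give the aromatic 4-pyranone, while the non-chelated 5'-OH is at worst transiently O-formylated and freed again in the aqueous work-up; no stereocentre is involved.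

**Compound list**
1 | 2-methoxybenzene-1,4-diol (methoxyhydroquinone) | COc1cc(O)ccc1O | starting material
2 | 2-(3,4,5-trimethoxyphenyl)acetic acid | COc1cc(CC(=O)O)cc(OC)c1OC | starting material
3 | 1-(2,5-dihydroxy-4-methoxyphenyl)-2-(3,4,5-trimethoxyphenyl)ethan-1-one | COc1cc(O)c(C(=O)Cc2cc(OC)c(OC)c(OC)c2)cc1O | intermediate
4 | (E)-1-(2,5-dihydroxy-4-methoxyphenyl)-3-(dimethylamino)-2-(3,4,5-trimethoxyphenyl)prop-2-en-1-one (geometry is of no consequence; it is lost on ring closure) | CN(C)/C=C(\c1cc(OC)c(OC)c(OC)c1)C(=O)c1cc(O)c(OC)cc1O | intermediate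
5 | 6-hydroxy-7-methoxy-3-(3,4,5-trimethoxyphenyl)-4H-chromen-4-one | COc1cc2occ(-c3cc(OC)c(OC)c(OC)c3)c(=O)c2cc1O | target

**Totals**
Total step count: 2. Longest linear sequence: 2.

**Steps most likely to fail**
The route has only two steps, so both are ranked; there is no third.

Rank 1, step 1. Risks: acylation at C-6 or C-3 of 1, air oxidation of the hydroquinone to the quinone in hot Lewis acid, and incomplete conversion.
Fallback for step 1 (sets out from compound 1, comes back at compound 3): change the electrophile from the acid to the nitrile, a Hoesch reaction. Compound 1 and commercial 2-(3,4,5-trimethoxyphenyl)acetonitrile (COc1cc(CC#N)cc(OC)c1OC) are treated with ZnCl2 and dry HCl gas in Et2O at 0 °C. The ketiminium salt 1-(2,5-dihydroxy-4-methoxyphenyl)-2-(3,4,5-trimethoxyphenyl)ethan-1-iminium chloride F1 precipitates and is filtered from non-basic by-products. Hydrolysis in water at 90 °C gives compound 3, which enters step 2 unchanged.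

Rank 2, step 2. Risks: O-formylation or O-mesylation of the free 5'-OH that does not reverse on work-up, Vilsmeier formylation of the electron-rich trimethoxyphenyl ring, and incomplete ring closure.
Fallback for step 2 (sets out from compound 1, comes back at compound 5): build ring C first as a 3-iodochromone and attach ring B by Suzuki–Miyaura coupling. Compound 1 is C-acetylated with acetic acid in BF3·OEt2 at 85 °C to 1-(2,5-dihydroxy-4-methoxyphenyl)ethan-1-one F2. The non-chelated 5-OH is benzylated selectively (BnBr, K2CO3, acetone, reflux) to 1-[5-(benzyloxy)-2-hydroxy-4-methoxyphenyl]ethan-1-one F3. DMF dimethyl acetal in toluene at 95 °C gives (E)-1-[5-(benzyloxy)-2-hydroxy-4-methoxyphenyl]-3-(dimethylamino)prop-2-en-1-one F4. I2 in CHCl3 at room temperature cyclises it, with loss of dimethylamine, to 6-(benzyloxy)-3-iodo-7-methoxy-4H-chromen-4-one F5. Coupling with 3,4,5-trimethoxyphenylboronic acid (zerovalent palladium catalyst Pd(PPh3)4, Na2CO3, DME/H2O, 80 °C) gives 6-(benzyloxy)-7-methoxy-3-(3,4,5-trimethoxyphenyl)-4H-chromen-4-one F6. Hydrogenolysis (H2, 1 atm, Pd/C, EtOAc/MeOH, room temperature, stopped at full conversion to spare the C-2/C-3 double bond) gives compound 5.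

**Further compounds**
F1 | step 1 | 1-(2,5-dihydroxy-4-methoxyphenyl)-2-(3,4,5-trimethoxyphenyl)ethan-1-iminium chloride | COc1cc(O)c(C(=[NH2+])Cc2cc(OC)c(OC)c(OC)c2)cc1O.[Cl-]
F2 | step 2 | 1-(2,5-dihydroxy-4-methoxyphenyl)ethan-1-one | COc1cc(O)c(C(C)=O)cc1O
F3 | step 2 | 1-[5-(benzyloxy)-2-hydroxy-4-methoxyphenyl]ethan-1-one | COc1cc(O)c(C(C)=O)cc1OCc1ccccc1
F4 | step 2 | (E)-1-[5-(benzyloxy)-2-hydroxy-4-methoxyphenyl]-3-(dimethylamino)prop-2-en-1-one | CN(C)/C=C/C(=O)c1cc(OCc2ccccc2)c(OC)cc1O
F5 | step 2 | 6-(benzyloxy)-3-iodo-7-methoxy-4H-chromen-4-one | COc1cc2occ(I)c(=O)c2cc1OCc1ccccc1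
F6 | step 2 | 6-(benzyloxy)-7-methoxy-3-(3,4,5-trimethoxyphenyl)-4H-chromen-4-one | COc1cc2occ(-c3cc(OC)c(OC)c(OC)c3)c(=O)c2cc1OCc1ccccc1
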